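**Retrosynthetic overview**

- The plan rests on the O1–C2–C3 segment of the furan ring. C2 is bonded both to the ring oxygen O1 and to the 4-hydroxy-3-methoxyphenyl ring, and C3 holds the formyl carbon. This is the atom pattern of a 3-arylidene-benzofuran-2(3H)-one whose lactone C–O bond has been opened.
- End game by functional-group changes only: ArOH ⇐ ArOBn, and C3–CHO ⇐ C3–CH2OH ⇐ C3–CO2Me (11).
- Key disconnection O1–C2: ester 11 ⇐ arylidene lactone 8 + methanol 9, by lactone methanolysis and iodine-mediated oxidative C–O closure.
- 8 ⇐ Knoevenagel condensation of lactone 6 with O-benzylvanillin 7. 6 ⇐ dihydroconiferyl alcohol 1 + glyoxylic acid 2, by ortho-hydroxyalkylation, benzylic hydrogenolysis and lactonisation/acetylation.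
- Ring order: both benzene rings are bought. A sacrificial lactone ring is closed in step 3 and opened again in step 5, where the furan ring is closed.

Key step: step 5

Remark on the chemistry: the target has no stereogenic element and is achiral, so no enantioselective step is needed. The only stereochemical feature on the way, the alkene geometry of 8, is erased in step 5.

**Route**

Step 1
Reactants: 1 4-(3-hydroxypropyl)-2-methoxyphenol (dihydroconiferyl alcohol); 2 glyoxylic acid
Product: 3 rac-2-hydroxy-2-[2-hydroxy-5-(3-hydroxypropyl)-3-methoxyphenyl]acetic acid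
Conditions: 2 (50% aq., 1.5 equiv), NaOH (3 equiv), H2O, N2, rt → 45 °C; then HCl to pH 1
Reagents that add atoms: none
Why: Hydroxyalkylation of a phenolate by glyoxylate (the electrophilic aromatic substitution used to make hydroxymandelic acids) should go to C6, the only free position ortho or para to the phenolate oxygen because the para position carries the side chain; the new carbinol centre forms as a racemate and is removed in step 2.

Step 2
Reactants: 3 rac-2-hydroxy-2-[2-hydroxy-5-(3-hydroxypropyl)-3-methoxyphenyl]acetic acid
Product: 4 2-[2-hydroxy-5-(3-hydroxypropyl)-3-methoxyphenyl]acetic acid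
Conditions: H2 (4 bar), 10% Pd/C, 1 M aq. HCl–1,4-dioxane (1:1), 70 °C
Reagents that add atoms: none
Why: Acid-promoted catalytic hydrogenolysis of the benzylic C–OH of a hydroxyaryl glycolic acid (the standard hydroxymandelic acid to hydroxyphenylacetic acid reduction), helped by the ortho hydroxyl through an o-quinone-methide-like cation, should remove only the carbinol oxygen and leave the arene, the methyl ether and the primary alcohol untouched.

Step 3
Reactants: 4 2-[2-hydroxy-5-(3-hydroxypropyl)-3-methoxyphenyl]acetic acid
Product: 6 3-(7-methoxy-2-oxo-2,3-dihydro-1-benzofuran-5-yl)propyl acetate, via hydroxy lactone 5 (not isolated)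
Conditions: TsOH·H2O (5 mol%), toluene, reflux (Dean–Stark); then Ac2O (1.5 equiv), rt
Reagents that add atoms: acetic anhydride, CC(=O)OC(C)=O
Why: Acid-catalysed azeotropic lactonisation of a 2-hydroxyarylacetic acid closes the five-membered aryl lactone intramolecularly (5-exo-trig), and the acid-catalysed acetylation that follows caps the primary alcohol so that it cannot transesterify the aryl lactone in the base-catalysed step 4; no base is present that could acylate the lactone enolate.

Step 4
Reactants: 6 3-(7-methoxy-2-oxo-2,3-dihydro-1-benzofuran-5-yl)propyl acetate; 7 4-(benzyloxy)-3-methoxybenzaldehyde (O-benzylvanillin)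
Product: 8 3-[(3E)-3-{[4-(benzyloxy)-3-methoxyphenyl]methylidene}-7-methoxy-2-oxo-2,3-dihydro-1-benzofuran-5-yl]propyl acetate
Conditions: 7 (1.05 equiv), piperidine (10 mol%), AcOH (10 mol%), toluene, reflux (Dean–Stark), Ar
Reagents that add atoms: none
Why: In this Knoevenagel condensation the C3 methylene of the lactone is strongly acidic (its enolate is an aromatic 2-oxidobenzofuran) and should condense with the non-enolisable aldehyde under piperidinium acetate catalysis with water removal, mainly to the E arylidene lactone; any Z isomer can be carried along because the geometry is erased in step 5.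

Step 5
Reactants: 8 3-[(3E)-3-{[4-(benzyloxy)-3-methoxyphenyl]methylidene}-7-methoxy-2-oxo-2,3-dihydro-1-benzofuran-5-yl]propyl acetate; 9 methanol
Product: 11 methyl 2-[4-(benzyloxy)-3-methoxyphenyl]-5-(3-hydroxypropyl)-7-methoxy-1-benzofuran-3-carboxylate, via ring-opened phenol ester 10 (not isolated)
Conditions: NaOMe (2.5 equiv), MeOH–THF (1:2), 0 °C → rt, Ar; then I2 (1.3 equiv), rt, dark; aq. Na2S2O3
Reagents that add atoms: sodium methoxide, [Na+].[O-]C (same methoxy pool as methanol 9)
Why: Proposed new method: methoxide cleaves the aryl lactone of 8 (and transesterifies the acetate) to the sodium phenoxide of cinnamate 10, an opening that is downhill because phenoxide is a much weaker base than methoxide; iodine then activates the stilbene-type C=C as an iodonium ion, whose positive charge sits at the benzylic carbon next to the 4-benzyloxy-3-methoxyphenyl ring. The phenoxide oxygen attacks that carbon and so closes the furan ring by a formally 5-endo closure (5-endo opening of the iodonium ion, or the equivalent iodination of the reversibly formed oxa-Michael enolate), and loss of HI across C2–C3 aromatises it while the former lactone carbonyl stays on C3 as the methyl ester. The closest known reaction type is the iodine/base oxidative cyclisation of 2-hydroxystilbenes to 2-arylbenzofurans, combined with the ring-opening/ring-closure logic of the Perkin coumarin-to-benzofuran rearrangement; new here are the ester on the α-carbon of the stilbene and its release in situ from a 3-arylidene lactone. No stereocentre is created, and both alkene isomers of 8 converge because the phenol ring rotates freely about its bond to the alkene. The step needs O-attack at the arylidene carbon to win over relactonisation and over oxidation elsewhere: the cation-stabilising alkoxyaryl group on that carbon, the irreversible aromatisation, the absence of any free ortho or para position on the phenoxide ring (no nuclear iodination) and the use of I2 instead of a hypervalent iodine oxidant (which would dearomatise the 2-methoxyphenol in methanol) should secure this.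

Step 6
Reactants: 11 methyl 2-[4-(benzyloxy)-3-methoxyphenyl]-5-(3-hydroxypropyl)-7-methoxy-1-benzofuran-3-carboxylate
Product: 12 3-{2-[4-(benzyloxy)-3-methoxyphenyl]-3-(hydroxymethyl)-7-methoxy-1-benzofuran-5-yl}propan-1-ol
Conditions: LiAlH4 (2.5 equiv), THF, 0 °C; H2O/aq. NaOH work-up
Reagents that add atoms: none
Why: Hydride reduction of the conjugated ester with LiAlH4 should give the primary carbinol, the free alcohol only consuming one hydride, while the aryl benzyl ether, the methyl ethers and the benzofuran are inert at 0 °C.

Step 7
Reactants: 12 3-{2-[4-(benzyloxy)-3-methoxyphenyl]-3-(hydroxymethyl)-7-methoxy-1-benzofuran-5-yl}propan-1-ol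
Product: 13 2-[4-(benzyloxy)-3-methoxyphenyl]-5-(3-hydroxypropyl)-7-methoxy-1-benzofuran-3-carbaldehyde
Conditions: activated MnO2 (15 equiv), CH2Cl2, rt
Reagents that add atoms: none
Why: Activated MnO2 oxidises benzylic-type carbinols selectively, so the benzofuran-3-ylmethanol should go to the aldehyde while the saturated primary alcohol of the side chain stays untouched, and over-oxidation to the acid does not occur with this reagent.

Step 8
Reactants: 13 2-[4-(benzyloxy)-3-methoxyphenyl]-5-(3-hydroxypropyl)-7-methoxy-1-benzofuran-3-carbaldehyde
Product: 14 2-(4-hydroxy-3-methoxyphenyl)-5-(3-hydroxypropyl)-7-methoxy-1-benzofuran-3-carbaldehyde (target)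
Conditions: H2 (1 atm), 10% Pd/C (5 mol%), EtOAc, rt; stopped at full conversion of 13
Reagents that add atoms: none
Why: Catalytic hydrogenolysis of an aryl benzyl ether over Pd/C is fast at 1 atm in a neutral aprotic solvent, whereas the 3-formyl group (a vinylogous formate, deactivated by O1) and the tetrasubstituted furan C=C should be reduced much more slowly, so the free phenol should be released without touching the aldehyde.

**Compound list**

1 | 4-(3-hydroxypropyl)-2-methoxyphenol (dihydroconiferyl alcohol) | COc1cc(CCCO)ccc1O | starting material
2 | glyoxylic acid (used as 50% aqueous solution) | O=CC(=O)O | starting material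
3 | rac-2-hydroxy-2-[2-hydroxy-5-(3-hydroxypropyl)-3-methoxyphenyl]acetic acid (racemate) | COc1cc(CCCO)cc(C(O)C(=O)O)c1O | intermediate
4 | 2-[2-hydroxy-5-(3-hydroxypropyl)-3-methoxyphenyl]acetic acid | COc1cc(CCCO)cc(CC(=O)O)c1O | intermediate
5 | 5-(3-hydroxypropyl)-7-methoxy-1-benzofuran-2(3H)-one (hydroxy lactone; not isolated) | COc1cc(CCCO)cc2c1OC(=O)C2 | intermediate
6 | 3-(7-methoxy-2-oxo-2,3-dihydro-1-benzofuran-5-yl)propyl acetate | COc1cc(CCCOC(C)=O)cc2c1OC(=O)C2 | intermediate
7 | 4-(benzyloxy)-3-methoxybenzaldehyde (O-benzylvanillin) | COc1cc(C=O)ccc1OCc1ccccc1 | starting material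
8 | 3-[(3E)-3-{[4-(benzyloxy)-3-methoxyphenyl]methylidene}-7-methoxy-2-oxo-2,3-dihydro-1-benzofuran-5-yl]propyl acetate | O=C1Oc2c(OC)cc(CCCOC(C)=O)cc2/C1=C\c1ccc(OCc2ccccc2)c(OC)c1 | intermediate
9 | methanol | CO | starting material
10 | methyl (2E)-3-[4-(benzyloxy)-3-methoxyphenyl]-2-[2-hydroxy-5-(3-hydroxypropyl)-3-methoxyphenyl]prop-2-enoate (ring-opened phenol ester, present as its sodium phenoxide; not isolated) | COC(=O)/C(=C/c1ccc(OCc2ccccc2)c(OC)c1)c1cc(CCCO)cc(OC)c1O | intermediate
11 | methyl 2-[4-(benzyloxy)-3-methoxyphenyl]-5-(3-hydroxypropyl)-7-methoxy-1-benzofuran-3-carboxylate | COC(=O)c1c(-c2ccc(OCc3ccccc3)c(OC)c2)oc2c(OC)cc(CCCO)cc12 | intermediate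
12 | 3-{2-[4-(benzyloxy)-3-methoxyphenyl]-3-(hydroxymethyl)-7-methoxy-1-benzofuran-5-yl}propan-1-ol | OCc1c(-c2ccc(OCc3ccccc3)c(OC)c2)oc2c(OC)cc(CCCO)cc12 | intermediate
13 | 2-[4-(benzyloxy)-3-methoxyphenyl]-5-(3-hydroxypropyl)-7-methoxy-1-benzofuran-3-carbaldehyde | O=Cc1c(-c2ccc(OCc3ccccc3)c(OC)c2)oc2c(OC)cc(CCCO)cc12 | intermediate
14 | 2-(4-hydroxy-3-methoxyphenyl)-5-(3-hydroxypropyl)-7-methoxy-1-benzofuran-3-carbaldehyde | COc1cc(-c2oc3c(OC)cc(CCCO)cc3c2C=O)ccc1O | target

**Step count and risks**

Total step count: 8. Longest linear sequence: 8 steps (1 → 14); the partners 2, 7 and 9 are bought.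

Steps most likely to fail:

1. Step 5 (labelled step). After the lactone has opened, the two-electron oxidation may not end in O1–C2 closure. Methanol may capture the benzylic cation, the electron-rich phenoxide may be oxidised to quinonoid material, hypoiodite may attack the freed primary alcohol, and any unoxidised open ester recloses to the lactone on acidification. Fallback with known chemistry, at the acyl instead of the arylidene oxidation level (acid-induced acyl-lactone rearrangement): it sets out from lactone 6. Commercial 4-(benzyloxy)-3-methoxybenzoic acid (COc1cc(C(=O)O)ccc1OCc1ccccc1) is converted with oxalyl chloride and catalytic DMF in CH2Cl2 into 4-(benzyloxy)-3-methoxybenzoyl chloride F1. Lactone 6 is acylated with it (Et3N, catalytic DMAP, CH2Cl2, 0 °C → rt; the enol ester formed first undergoes the DMAP-mediated O-to-C acyl shift) to give 3-{3-[4-(benzyloxy)-3-methoxybenzoyl]-7-methoxy-2-oxo-2,3-dihydro-1-benzofuran-5-yl}propyl acetate F2, a racemic, largely enolised β-keto lactone. Heating F2 in methanolic HCl should open the lactone to the methyl ester, let the freed phenol add to the aryl ketone, dehydrate to the benzofuran and remove the acetate by transesterification. The route is rejoined at ester 11.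

2. Step 8. The formyl group may be over-reduced to the carbinol or the methyl group before debenzylation is complete, or the catalyst may be poisoned by traces of iodide or manganese carried over. Fallback by changing the order so that no aldehyde is present during hydrogenolysis: it sets out from ester 11. Hydrogenolysis (H2, Pd/C, EtOAc–MeOH, rt) should give methyl 2-(4-hydroxy-3-methoxyphenyl)-5-(3-hydroxypropyl)-7-methoxy-1-benzofuran-3-carboxylate F3. Reduction with excess LiAlH4 (THF, 0 °C → rt, buffered work-up with Rochelle salt) should give 4-[3-(hydroxymethyl)-5-(3-hydroxypropyl)-7-methoxy-1-benzofuran-2-yl]-2-methoxyphenol F4. Oxidation of the heteroaryl carbinol with activated MnO2 in acetone, in the way hydroxycinnamyl alcohols are oxidised in the presence of their free phenol, comes back to the route at target 14.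

3. Step 4. The amine catalyst may open the aryl lactone, the lactone enolate may couple oxidatively at C3 if air is admitted, and the electron-rich aldehyde may condense slowly. Fallback by a Perkin–Oglialoro condensation that needs neither the isolated lactone nor an amine nucleophile: it sets out from acid 4 and aldehyde 7, which are heated in acetic anhydride with triethylamine at 110 °C. Lactonisation, acetylation of the primary alcohol and condensation through the acetylated aldol should then occur in one operation, and the route is rejoined at arylidene lactone 8.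

**Further compounds**

F1 | step 5 | 4-(benzyloxy)-3-methoxybenzoyl chloride | COc1cc(C(=O)Cl)ccc1OCc1ccccc1
F2 | step 5 | 3-{3-[4-(benzyloxy)-3-methoxybenzoyl]-7-methoxy-2-oxo-2,3-dihydro-1-benzofuran-5-yl}propyl acetate (racemic keto form, in equilibrium with its enol) | COc1cc(CCCOC(C)=O)cc2c1OC(=O)C2C(=O)c1ccc(OCc2ccccc2)c(OC)c1
F3 | step 8 | methyl 2-(4-hydroxy-3-methoxyphenyl)-5-(3-hydroxypropyl)-7-methoxy-1-benzofuran-3-carboxylate | COC(=O)c1c(-c2ccc(O)c(OC)c2)oc2c(OC)cc(CCCO)cc12
F4 | step 8 | 4-[3-(hydroxymethyl)-5-(3-hydroxypropyl)-7-methoxy-1-benzofuran-2-yl]-2-methoxyphenol | COc1cc(-c2oc3c(OC)cc(CCCO)cc3c2CO)ccc1O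
F0 | step 4 | none | none
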